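**Plan**
1. Retrosynthesis: the C2 and C6 acetates, the C11=C13 methylene and the epoxide C5–O bond are taken off first. The ten-membered carbocycle is then cut at C3–C4 (aldol), the side chain at C8–C9 (vinylogous aldol), the lactone at O8–C12, and the chain at C7–C8 (conjugate addition), C7=C11 (Wittig) and C4–C15 (Grignard).
2. Enabling feature: in ring C1–C10 the fully substituted C4 (C15 methyl, epoxide oxygen) stands 1,3 to oxygen-bearing C2. C2–C3–C4 is therefore a masked tertiary β-hydroxy ketone, and the ring can be closed by joining a C3 enolate of a C2 ketone to a C4 methyl ketone.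
3. Forward: L-tartrate supplies C4–C7; C11/C12, C8 and then C9–C10(C14)–C1–C2–C3 (from mesityl oxide) are added. The γ-lactone closes first (step 15), the ten-membered ring second (step 19), the epoxide third (step 24); methylenation and acetylation finish.
4. Stereochemistry: C5 and C6 come from L-tartrate; C7 from anti-selective cuprate addition next to C6; C8 from Felkin–Anh addition next to C7; C4 from samarium chelation to the C5 ether; C2 from reduction directed by the C4 hydroxyl; C5 is inverted when the epoxide closes.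

Key step: step 19

Remark: atoms carry germacrane numbers (ring C1–C10; lactone carbons C11 and C12 on C7, ring oxygen on C8; C13 exocyclic methylene; C14 methyl on C10; C15 methyl on C4). NAP = 2-naphthylmethyl, PMB = 4-methoxybenzyl, TBS = tert-butyldimethylsilyl, TMS = trimethylsilyl. The configurations at C4 in 6–22 and at C11 in 33–34 are immaterial because both carbons become sp2 later; the SMILES show the expected major C4 epimer and leave C11 open.

Step 1
Reactants: 1 diethyl L-tartrate
Product: 2 diethyl 2,3-O-(2-naphthylmethylene)-L-tartrate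
Conditions: 2-naphthaldehyde, TsOH·H2O (cat.), toluene, reflux (Dean–Stark)
Reagents that add atoms: 2-naphthaldehyde, O=Cc1ccc2ccccc2c1
Why: Acid-catalysed acetalisation of the 1,2-diol with azeotropic removal of water should give the trans-dioxolane, whose acetal carbon is not stereogenic because the diester is twofold-symmetric, and neither tartrate centre is touched.

Step 2
Reactants: 2 diethyl 2,3-O-(2-naphthylmethylene)-L-tartrate
Product: 3 2-O-(2-naphthylmethyl)-L-threitol
Conditions: LiAlH4, AlCl3, Et2O/CH2Cl2, 0 °C → reflux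
Reagents that add atoms: none
Why: Alane from LiAlH4/AlCl3 reduces both esters and opens the arylmethylene acetal reductively (the known conversion of benzylidene tartrates into 2-O-benzylthreitols), and the symmetry of 2 allows only one mono-ether, which places the NAP group on C5.

Step 3
Reactants: 3 2-O-(2-naphthylmethyl)-L-threitol
Product: 4 3,4-O-isopropylidene-2-O-(2-naphthylmethyl)-L-threitol
Conditions: Me2C(OMe)2, TsOH (cat.), acetone, 25 °C
Reagents that add atoms: 2,2-dimethoxypropane, COC(C)(C)OC
Why: Transketalisation under thermodynamic control should place the isopropylidene group on the terminal 1,2-diol (O6/O7, dioxolane preferred over a 1,3-dioxane) and leave only the C4 hydroxyl free.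

Step 4
Reactants: 4 3,4-O-isopropylidene-2-O-(2-naphthylmethyl)-L-threitol
Product: 5 3,4-O-isopropylidene-2-O-(2-naphthylmethyl)-L-threose (C4 aldehyde)
Conditions: Dess–Martin periodinane, CH2Cl2, 0 → 25 °C
Reagents that add atoms: none
Why: Dess–Martin oxidation of the primary alcohol proceeds under neutral conditions that should not epimerise the α-alkoxy centre C5.

Step 5
Reactants: 5 3,4-O-isopropylidene-2-O-(2-naphthylmethyl)-L-threose
Product: 6 (4R)-C4 methyl carbinol (C15–C4(OH)–C5(ONAP)–C6/C7 acetonide)
Conditions: CH3MgBr, Et2O, −78 °C; then H2O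
Reagents that add atoms: methylmagnesium bromide, C[Mg]Br
Why: Grignard addition through the Cram chelate between the aldehyde oxygen and the C5 ether oxygen should give mainly the 4,5-syn carbinol, and the C4 configuration does not matter because C4 is oxidised in step 18.

Step 6
Reactants: 6 (4R)-C4 methyl carbinol
Product: 7 C4 PMB ether
Conditions: NaH, 4-MeOC6H4CH2Cl, Bu4NI (cat.), THF/DMF, 0 → 25 °C
Reagents that add atoms: 4-methoxybenzyl chloride, COc1ccc(CCl)cc1
Why: Williamson etherification masks C4–OH with a group that survives acid, base and fluoride and can later be removed oxidatively in the presence of the NAP ether.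

Step 7
Reactants: 7 C4 PMB ether
Product: 8 C6/C7 diol
Conditions: AcOH/H2O (4:1), 40 °C
Reagents that add atoms: none
Why: Acetal hydrolysis in aqueous acetic acid cleaves the terminal isopropylidene group while the two benzyl-type ethers stay intact.

Step 8
Reactants: 8 C6/C7 diol
Product: 9 C6/C7 bis-TBS ether
Conditions: tBuMe2SiOTf, 2,6-lutidine, CH2Cl2, −78 → 0 °C
Reagents that add atoms: tert-butyldimethylsilyl triflate, CC(C)(C)[Si](C)(C)OS(=O)(=O)C(F)(F)F
Why: Silylation with the silyl triflate is fast enough to cap the hindered secondary C6 hydroxyl as well as the primary one.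

Step 9
Reactants: 9 C6/C7 bis-TBS ether
Product: 10 C7 primary alcohol (C6–OTBS)
Conditions: HF·pyridine, pyridine, THF, 0 °C
Reagents that add atoms: none
Why: Buffered HF·pyridine should cleave the primary silyl ether much faster than the hindered secondary one (selective desilylation).

Step 10
Reactants: 10 C7 primary alcohol
Product: 11 C7 aldehyde
Conditions: Dess–Martin periodinane, CH2Cl2, 0 → 25 °C
Reagents that add atoms: none
Why: Dess–Martin oxidation should give the α-silyloxy aldehyde without epimerisation at C6.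

Step 11
Reactants: 11 C7 aldehyde
Product: 12 methyl (E)-enoate (C7=C11, C12 ester)
Conditions: Ph3P=CHCO2Me, CH2Cl2, 25 °C
Reagents that add atoms: methyl (triphenylphosphoranylidene)acetate, COC(=O)C=P(c1ccccc1)(c1ccccc1)c1ccccc1
Why: Wittig olefination with the stabilised ylide in an aprotic solvent should give the E-enoate and adds C11 and C12.

Step 12
Reactants: 12 methyl (E)-enoate
Product: 14 (7R)-C7 vinyl ester, via silyl ketene acetal 13 (not isolated)
Conditions: CH2=CHMgBr, CuI, Me3SiCl, THF, −78 °C; then aq. NH4Cl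
Reagents that add atoms: vinylmagnesium bromide, C=C[Mg]Br
Why: Me3SiCl-accelerated conjugate addition of the vinyl cuprate to the E-γ-silyloxy enoate should take place anti to the C6–O bond (modified Felkin–Anh model for 1,2-induction), which sets C7 and brings in C8.

Step 13
Reactants: 14 (7R)-C7 vinyl ester
Product: 15 C8 aldehyde
Conditions: OsO4 (cat.), NaIO4, 2,6-lutidine, dioxane/H2O, 25 °C
Reagents that add atoms: sodium periodate (oxygen delivered through OsO4), [Na+].[O-][I](=O)(=O)=O
Why: Lemieux–Johnson cleavage turns the terminal vinyl group into the C8 aldehyde and spares the electron-rich PMB and NAP ethers that ozone could attack.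

Step 14
Reactants: 16 mesityl oxide
Product: 17 (Z)-2-methyl-4-(trimethylsilyloxy)penta-1,3-diene
Conditions: Me3SiCl, Et3N, DMF, 90 °C; fractional distillation
Reagents that add atoms: chlorotrimethylsilane, C[Si](C)(C)Cl
Why: Silylation under equilibrating conditions should favour the conjugated dienol ether from γ-deprotonation, the C9–C10(C14)–C1–C2–C3 unit with its nucleophilic terminus at C9, and distillation removes any cross-conjugated isomer.

Step 15
Reactants: 15 C8 aldehyde; 17 (Z)-2-methyl-4-(trimethylsilyloxy)penta-1,3-diene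
Product: 19 (7R,8S)-trans-lactone methyl enone, via C8 hydroxy ester 18 (not isolated)
Conditions: B(C6F5)3, CH2Cl2/Et2O, −78 °C; aq. NaHCO3; then camphorsulfonic acid (cat.), CH2Cl2, 25 °C
Reagents that add atoms: none
Why: Vinylogous Mukaiyama aldol addition at the diene terminus C9, promoted by a monodentate borane that cannot chelate, should follow the Felkin–Anh path with the C6 branch on C7 anti to the nucleophile; this sets C8, gives the E-enone from the s-trans diene, and acid then closes the trans γ-lactone (5-exo-trig transesterification).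

Step 16
Reactants: 19 (7R,8S)-trans-lactone methyl enone
Product: 21 bromomethyl enone (C4–OPMB), via TMS dienol ether 20 (not isolated)
Conditions: LiN(SiMe3)2, Me3SiCl, THF, −78 °C; then N-bromosuccinimide, −78 → 0 °C
Reagents that add atoms: N-bromosuccinimide, O=C1CCC(=O)N1Br
Why: Kinetic deprotonation of the enone at the α′-methyl group C3 (more acidic than the lactone CH2) with in-situ silylation gives the cross-conjugated silyl dienol ether, which N-bromosuccinimide brominates at its terminal carbon.

Step 17
Reactants: 21 bromomethyl enone (C4–OPMB)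
Product: 22 bromomethyl enone C4 alcohol
Conditions: (NH4)2Ce(NO3)6, MeCN/H2O (9:1), 0 °C
Reagents that add atoms: none
Why: Single-electron oxidative cleavage removes the electron-rich PMB ether, while NAP ethers are known to survive these conditions and the bromo ketone, lactone and silyl ether are not affected.

Step 18
Reactants: 22 bromomethyl enone C4 alcohol
Product: 23 (5R,6S,7R,8S)-bromomethyl enone C4 methyl ketone (cyclisation precursor)
Conditions: Dess–Martin periodinane, CH2Cl2, 0 → 25 °C
Reagents that add atoms: none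
Why: Dess–Martin oxidation under non-basic conditions gives the α-alkoxy methyl ketone without β-elimination of the C6 silyloxy group and removes the C4 stereocentre.

Step 19
Reactants: 23 (5R,6S,7R,8S)-bromomethyl enone C4 methyl ketone
Product: 26 (4R,5R,6S,7R,8S)-4-hydroxy-2-oxo germacrenolide, via samarium enolate 24 (not isolated), via samarium aldolate 25 (not isolated)
Conditions: SmI2 (2.2 equiv), THF, −78 °C, slow addition of 23 (final 2 mM); then pH 7 buffer
Reagents that add atoms: none
Why: SmI2 transfers two electrons to the C3–Br bond of the bromomethyl enone, by far the most easily reduced site, and gives the trivalent samarium enolate 24 regiospecifically at C3; this adds to the C4 methyl ketone to form the C3–C4 bond, and the samarium aldolate 25, which should not revert at −78 °C, is protonated on quench. The closest known reaction type is the SmI2-promoted intramolecular Reformatsky-type aldol cyclisation of α-bromo carbonyl compounds, which is established for medium and large carbocycles. The ten-membered ring C1–C10 closes in the 10-(enolendo)-exo-trig mode, the E-olefin and the trans-lactone holding C3 and C4 within reach and high dilution suppressing intermolecular aldol addition. The new stereocentre C4 (R) is controlled by chelation of trivalent samarium between the C4 carbonyl oxygen and the C5 naphthylmethyl ether oxygen, so that C3 attacks the carbonyl face anti to C6 and the 4,5-syn relationship results. The step needs chemoselectivity for C–Br reduction over reductive cleavage of the α-alkoxy ketone and over ketyl formation at the lactone or enone, which the much faster reduction of α-bromo ketones at −78 °C with only 2.2 equivalents of SmI2 secures. It also needs cyclisation to outrun protonation of the enolate, which aprotic THF and the internal, chelated ketone acceptor secure.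

Step 20
Reactants: 26 (4R,5R,6S,7R,8S)-4-hydroxy-2-oxo germacrenolide
Product: 28 (2S)-2,4-syn diol, via diethylboron chelate 27 (not isolated)
Conditions: Et2BOMe, THF/MeOH (4:1), −78 °C; NaBH4; then AcOH, MeOH co-evaporation
Reagents that add atoms: none
Why: In this Narasaka–Prasad reduction the boron ties the C4 hydroxyl and the C2 carbonyl into a six-membered chelate and borohydride attacks C2 from outside in the axial sense, which should give the 2,4-syn diol (2S) by 1,2-reduction of the enone.

Step 21
Reactants: 28 (2S)-2,4-syn diol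
Product: 29 C2 TBS ether
Conditions: tBuMe2SiOTf (1.1 equiv), 2,6-lutidine, CH2Cl2, −78 °C
Reagents that add atoms: tert-butyldimethylsilyl triflate, CC(C)(C)[Si](C)(C)OS(=O)(=O)C(F)(F)F
Why: At −78 °C one equivalent of silyl triflate should silylate the secondary allylic C2 hydroxyl and leave the hindered tertiary C4 hydroxyl free.

Step 22
Reactants: 29 C2 TBS ether
Product: 30 4,5-diol
Conditions: DDQ, CH2Cl2/H2O (10:1), 25 °C
Reagents that add atoms: none
Why: Oxidative cleavage of the NAP ether by DDQ in wet solvent frees C5–OH, the water intercepting the oxocarbenium ion before the neighbouring C4 hydroxyl can form a cyclic acetal.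

Step 23
Reactants: 30 4,5-diol
Product: 31 C5 mesylate
Conditions: CH3SO2Cl, Et3N, CH2Cl2, 0 °C
Reagents that add atoms: methanesulfonyl chloride, CS(=O)(=O)Cl
Why: Sulfonylation through the sulfene should take the secondary C5 hydroxyl only, since the tertiary C4 hydroxyl does not react under these conditions.

Step 24
Reactants: 31 C5 mesylate
Product: 32 (4R,5S)-4,5-epoxide
Conditions: NaH, THF, 0 → 25 °C
Reagents that add atoms: none
Why: Intramolecular Williamson etherification (3-exo-tet): the C4 alkoxide displaces the C5 mesylate from the rear, so C5 is inverted and C4 retained, which gives the cis-fused epoxide of the target.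

Step 25
Reactants: 32 (4R,5S)-4,5-epoxide
Product: 33 C11 dimethylaminomethyl lactone (Mannich base)
Conditions: LiN(iPr)2, THF, −78 °C; then CH2=NMe2+ I−, −78 → 25 °C
Reagents that add atoms: N,N-dimethylmethyleneiminium iodide, C=[N+](C)C.[I-]
Why: Mannich-type alkylation of the lactone lithium enolate with Eschenmoser's salt brings in C13; the new C11 centre is not controlled and is removed in the next step.

Step 26
Reactants: 33 C11 dimethylaminomethyl lactone
Product: 35 α-methylene lactone, via trimethylammonium iodide 34 (not isolated)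
Conditions: CH3I, MeOH, 25 °C; then aq. NaHCO3, CH2Cl2, 25 °C
Reagents that add atoms: none
Why: Quaternisation followed by mild-base β-elimination (Hofmann type, E1cB at the lactone α-carbon) should give the exocyclic C11=C13 double bond without touching the epoxide.

Step 27
Reactants: 35 α-methylene lactone
Product: 36 2,6-diol
Conditions: HF·pyridine, pyridine, THF, 0 → 25 °C
Reagents that add atoms: none
Why: Buffered fluoride desilylation under weakly acidic conditions avoids alkoxide formation at C6, and with it translactonisation, and should be too mild to open the epoxide.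

Step 28
Reactants: 36 2,6-diol
Product: 37 target diacetate CNP0270851.3
Conditions: Ac2O, pyridine, 4-dimethylaminopyridine (cat.), CH2Cl2, 0 → 25 °C
Reagents that add atoms: acetic anhydride, CC(=O)OC(C)=O
Why: Nucleophile-catalysed acylation esterifies both secondary hydroxyl groups; no stereocentre is affected.

**Compound list**
1 | diethyl L-tartrate, diethyl (2R,3R)-2,3-dihydroxybutanedioate | CCOC(=O)[C@H](O)[C@@H](O)C(=O)OCC | starting material
2 | diethyl (4R,5R)-2-(naphthalen-2-yl)-1,3-dioxolane-4,5-dicarboxylate | CCOC(=O)[C@@H]1OC(c2ccc3ccccc3c2)O[C@H]1C(=O)OCC | intermediate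
3 | 2-O-(2-naphthylmethyl)-L-threitol, (2S,3S)-3-(naphthalen-2-ylmethoxy)butane-1,2,4-triol; C4–C7 unit, ether on C5 | OC[C@H](OCc1ccc2ccccc2c1)[C@@H](O)CO | intermediate
4 | 3,4-O-isopropylidene-2-O-(2-naphthylmethyl)-L-threitol; free C4–OH, acetonide on O6/O7 | OC[C@H](OCc1ccc2ccccc2c1)[C@@H]3COC(C)(C)O3 | intermediate
5 | 3,4-O-isopropylidene-2-O-(2-naphthylmethyl)-L-threose; C4 aldehyde | O=C[C@H](OCc1ccc2ccccc2c1)[C@@H]3COC(C)(C)O3 | intermediate
6 | (4R)-C4 methyl carbinol, 4,5-syn; C5–ONAP, O6/O7 acetonide | C[C@@H](O)[C@H](OCc1ccc2ccccc2c1)[C@@H]3COC(C)(C)O3 | intermediate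
7 | C4 PMB ether of 6 | C[C@@H](OCc4ccc(OC)cc4)[C@H](OCc1ccc2ccccc2c1)[C@@H]3COC(C)(C)O3 | intermediate
8 | C6/C7 diol; C4–OPMB, C5–ONAP | C[C@@H](OCc3ccc(OC)cc3)[C@H](OCc1ccc2ccccc2c1)[C@@H](O)CO | intermediate
9 | C6/C7 bis-TBS ether | C[C@@H](OCc3ccc(OC)cc3)[C@H](OCc1ccc2ccccc2c1)[C@@H](O[Si](C)(C)C(C)(C)C)CO[Si](C)(C)C(C)(C)C | intermediate
10 | C7 primary alcohol; C6–OTBS | C[C@@H](OCc3ccc(OC)cc3)[C@H](OCc1ccc2ccccc2c1)[C@@H](O[Si](C)(C)C(C)(C)C)CO | intermediate
11 | C7 aldehyde | C[C@@H](OCc3ccc(OC)cc3)[C@H](OCc1ccc2ccccc2c1)[C@@H](O[Si](C)(C)C(C)(C)C)C=O | intermediate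
12 | methyl (E)-enoate; C7=C11, C12 ester | C[C@@H](OCc3ccc(OC)cc3)[C@H](OCc1ccc2ccccc2c1)[C@@H](O[Si](C)(C)C(C)(C)C)/C=C/C(=O)OC | intermediate
13 | TMS ketene acetal of 14; ketene acetal geometry not defined | COC(O[Si](C)(C)C)=C[C@H](C=C)[C@H](O[Si](C)(C)C(C)(C)C)[C@@H](OCc1ccc2ccccc2c1)[C@H](OCc3ccc(OC)cc3)C | intermediate (not isolated)
14 | (7R)-C7 vinyl methyl ester; vinyl anti to C6–O | COC(=O)C[C@H](C=C)[C@H](O[Si](C)(C)C(C)(C)C)[C@@H](OCc1ccc2ccccc2c1)[C@H](OCc3ccc(OC)cc3)C | intermediate
15 | C8 aldehyde; C7 as in 14 | COC(=O)C[C@H](C=O)[C@H](O[Si](C)(C)C(C)(C)C)[C@@H](OCc1ccc2ccccc2c1)[C@H](OCc3ccc(OC)cc3)C | intermediate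
16 | mesityl oxide, 4-methylpent-3-en-2-one | CC(C)=CC(C)=O | starting material
17 | (Z)-2-methyl-4-(trimethylsilyloxy)penta-1,3-diene | C=C(C)/C=C(/C)O[Si](C)(C)C | intermediate
18 | (8S)-C8 hydroxy methyl ester with (E)-enone side chain | COC(=O)C[C@H]([C@@H](O)C/C(C)=C/C(C)=O)[C@H](O[Si](C)(C)C(C)(C)C)[C@@H](OCc1ccc2ccccc2c1)[C@H](OCc3ccc(OC)cc3)C | intermediate (not isolated)
19 | (7R,8S)-trans-γ-lactone with (E)-2-methyl-4-oxopent-2-enyl chain on C8; C4–OPMB, C5–ONAP, C6–OTBS | CC(=O)/C=C(C)/C[C@@H]1OC(=O)C[C@H]1[C@H](O[Si](C)(C)C(C)(C)C)[C@@H](OCc2ccc3ccccc3c2)[C@H](OCc4ccc(OC)cc4)C | intermediate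
20 | TMS dienol ether of 19 (C3=C2–OTMS) | C=C(O[Si](C)(C)C)/C=C(C)/C[C@@H]1OC(=O)C[C@H]1[C@H](O[Si](C)(C)C(C)(C)C)[C@@H](OCc2ccc3ccccc3c2)[C@H](OCc4ccc(OC)cc4)C | intermediate (not isolated)
21 | bromomethyl (E)-enone, C4–OPMB | BrCC(=O)/C=C(C)/C[C@@H]1OC(=O)C[C@H]1[C@H](O[Si](C)(C)C(C)(C)C)[C@@H](OCc2ccc3ccccc3c2)[C@H](OCc4ccc(OC)cc4)C | intermediate
22 | bromomethyl (E)-enone, C4–OH | BrCC(=O)/C=C(C)/C[C@@H]1OC(=O)C[C@H]1[C@H](O[Si](C)(C)C(C)(C)C)[C@@H](OCc2ccc3ccccc3c2)[C@H](O)C | intermediate
23 | (5R,6S,7R,8S)-bromomethyl (E)-enone C4 methyl ketone; C5–ONAP, C6–OTBS; cyclisation precursor | BrCC(=O)/C=C(C)/C[C@@H]1OC(=O)C[C@H]1[C@H](O[Si](C)(C)C(C)(C)C)[C@@H](OCc2ccc3ccccc3c2)C(C)=O | intermediate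
24 | samarium enolate of 23 (C3=C2–OSmI2) | C=C(O[Sm](I)I)/C=C(C)/C[C@@H]1OC(=O)C[C@H]1[C@H](O[Si](C)(C)C(C)(C)C)[C@@H](OCc2ccc3ccccc3c2)C(C)=O | intermediate (not isolated)
25 | samarium aldolate of 26 (C4–OSmI2) | C1C(=O)O[C@H]2C/C(C)=C/C(=O)C[C@@](C)(O[Sm](I)I)[C@H](OCc3ccc4ccccc4c3)[C@@H](O[Si](C)(C)C(C)(C)C)[C@H]12 | intermediate (not isolated)
26 | (4R,5R,6S,7R,8S)-4-hydroxy-2-oxo-13-norgermacr-1(10)E-en-12,8-olide; C5–ONAP, C6–OTBS | C1C(=O)O[C@H]2C/C(C)=C/C(=O)C[C@@](C)(O)[C@H](OCc3ccc4ccccc4c3)[C@@H](O[Si](C)(C)C(C)(C)C)[C@H]12 | intermediate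
27 | diethylboron chelate of 26 (C4–O–BEt2 bound to C2=O) | C1C(=O)O[C@H]2C/C(C)=C/C(=O)C[C@@](C)(OB(CC)CC)[C@H](OCc3ccc4ccccc4c3)[C@@H](O[Si](C)(C)C(C)(C)C)[C@H]12 | intermediate (not isolated)
28 | (2S)-2,4-syn diol | C1C(=O)O[C@H]2C/C(C)=C/[C@@H](O)C[C@@](C)(O)[C@H](OCc3ccc4ccccc4c3)[C@@H](O[Si](C)(C)C(C)(C)C)[C@H]12 | intermediate
29 | C2 TBS ether; C4–OH free | C1C(=O)O[C@H]2C/C(C)=C/[C@@H](O[Si](C)(C)C(C)(C)C)C[C@@](C)(O)[C@H](OCc3ccc4ccccc4c3)[C@@H](O[Si](C)(C)C(C)(C)C)[C@H]12 | intermediate
30 | 4,5-diol; C2 and C6 TBS ethers | C1C(=O)O[C@H]2C/C(C)=C/[C@@H](O[Si](C)(C)C(C)(C)C)C[C@@](C)(O)[C@H](O)[C@@H](O[Si](C)(C)C(C)(C)C)[C@H]12 | intermediate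
31 | C5 mesylate | C1C(=O)O[C@H]2C/C(C)=C/[C@@H](O[Si](C)(C)C(C)(C)C)C[C@@](C)(O)[C@H](OS(C)(=O)=O)[C@@H](O[Si](C)(C)C(C)(C)C)[C@H]12 | intermediate
32 | (4R,5S)-4,5-epoxide; C2 and C6 TBS ethers | C1C(=O)O[C@H]2C/C(C)=C/[C@@H](O[Si](C)(C)C(C)(C)C)C[C@@]3(C)O[C@H]3[C@@H](O[Si](C)(C)C(C)(C)C)[C@H]12 | intermediate
33 | C11 dimethylaminomethyl lactone; C11 epimers | CN(C)CC1C(=O)O[C@H]2C/C(C)=C/[C@@H](O[Si](C)(C)C(C)(C)C)C[C@@]3(C)O[C@H]3[C@@H](O[Si](C)(C)C(C)(C)C)[C@H]12 | intermediate
34 | C11 trimethylammoniomethyl lactone iodide | C[N+](C)(C)CC1C(=O)O[C@H]2C/C(C)=C/[C@@H](O[Si](C)(C)C(C)(C)C)C[C@@]3(C)O[C@H]3[C@@H](O[Si](C)(C)C(C)(C)C)[C@H]12.[I-] | intermediate (not isolated)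
35 | α-methylene lactone; C2 and C6 TBS ethers | C=C1C(=O)O[C@H]2C/C(C)=C/[C@@H](O[Si](C)(C)C(C)(C)C)C[C@@]3(C)O[C@H]3[C@@H](O[Si](C)(C)C(C)(C)C)[C@H]12 | intermediate
36 | 2,6-diol | C=C1C(=O)O[C@H]2C/C(C)=C/[C@@H](O)C[C@@]3(C)O[C@H]3[C@@H](O)[C@H]12 | intermediate
37 | CNP0270851.3, (2S,4R,5S,6S,7R,8S)-2,6-diacetoxy-4,5-epoxygermacra-1(10)E,11(13)-dien-12,8-olide | C=C1C(=O)O[C@H]2C/C(C)=C/[C@@H](OC(C)=O)C[C@@]3(C)O[C@H]3[C@@H](OC(C)=O)[C@H]12 | target

**Totals**
Total step count: 28.
Longest linear sequence: 27 steps (steps 1–13 and 15–28, from diethyl L-tartrate); step 14 is a one-step branch from mesityl oxide.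

**Steps most likely to fail**

Step 19 (ring closure). The samarium enolate may be protonated before it cyclises (simple loss of bromine). It may also add intermolecularly, the C5 ether may be lost reductively from the α-alkoxy ketone, or the enolate may add to the wrong face of C4. Fallback, setting out from 23: reductive silylation of the bromo ketone with Zn and Me3SiCl (TMEDA, Et2O, 0 °C) should give regiospecifically the trimethylsilyl dienol ether F1. This is closed by an intramolecular Mukaiyama aldol addition under TiCl4 chelation of the C4 carbonyl and the C5 ether (CH2Cl2, −78 °C, high dilution). The fallback rejoins the route at 26.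

Step 15 (vinylogous aldol addition and lactonisation). 1,3-Induction from the C6 silyl ether may work against Felkin control and erode the facial selectivity at C8. The dienol ether may also react through its α-carbon, or the C10=C1 geometry may scramble. Fallback, setting out from 15: methallylboration with (−)-B-methallyldiisopinocampheylborane (from (+)-α-pinene; Et2O, −78 °C; NaBO3 work-up) puts C8 under reagent control, its Si-face preference matching the Felkin sense, and gives the C8 homoallylic alcohol F2. Camphorsulfonic acid closes this to the methallyl lactone F3. Cross-metathesis of F3 with 3-buten-2-one (second-generation Hoveyda–Grubbs catalyst, (H2IMes)Cl2Ru=CH(C6H4-2-OiPr), CH2Cl2, 40 °C) then builds the E-enone and rejoins the route at 19.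

Step 20 (directed reduction). The conformation of the ten-membered enone may expose the wrong face of C2 to external hydride and override delivery through the boron chelate, or conjugate reduction may compete. Fallback, setting out from 26: Corey–Bakshi–Shibata reduction with BH3·SMe2 and the (R)-B-methyl oxazaborolidine derived from diphenylprolinol (toluene, −40 °C) puts C2 under catalyst control. The alkenyl side acts as the large group, which should give the 2S alcohol. This fallback creates no new compound (F0) and rejoins the route at 28.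

**Further compounds**
F1 | step 19 | trimethylsilyl dienol ether of 23 (C3=C2–OTMS, C4 methyl ketone intact) | C=C(O[Si](C)(C)C)/C=C(C)/C[C@@H]1OC(=O)C[C@H]1[C@H](O[Si](C)(C)C(C)(C)C)[C@@H](OCc2ccc3ccccc3c2)C(C)=O
F2 | step 15 | (8S)-C8 homoallylic alcohol methyl ester (2-methylallyl on C8) | COC(=O)C[C@H]([C@@H](O)CC(C)=C)[C@H](O[Si](C)(C)C(C)(C)C)[C@@H](OCc1ccc2ccccc2c1)[C@H](OCc3ccc(OC)cc3)C
F3 | step 15 | (7R,8S)-trans-lactone with 2-methylallyl group on C8 | C=C(C)C[C@@H]1OC(=O)C[C@H]1[C@H](O[Si](C)(C)C(C)(C)C)[C@@H](OCc2ccc3ccccc3c2)[C@H](OCc4ccc(OC)cc4)C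
F0 | step 20 | none | none
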